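0.0506 min⁻¹ is the fade constant of the gamma run, the fractional loss of its rate per minute, as read from the two last intervals between its readings.

| setting | gamma | delta | epsilon | alpha |
|---|---|---|---|---|
| Sub | 0.150 M | 0.0900 M | 0.0750 M | 0.150 M |
| Rgt | 0.180 M | 0.120 M | 0.180 M | 0.180 M |
| Cat | 0.00450 M | 0.00450 M | 0.00450 M | 0.00450 M |
| time |  |  |  | 220 min |

| run | time / min | [Prd] / M |
|---|---|---|
| gamma run | 3.1 | 0.0160 |
| gamma run | 9.5 | 0.0370 |
| gamma run | 18 | 0.0510 |
| gamma run | 29 | 0.0610 |
| gamma run | 41 | 0.0653 |
| gamma run | 55 | 0.0679 |
| delta run | 3.1 | 0.0099 |
| delta run | 9.5 | 0.0252 |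
| delta run | 18 | 0.0356 |
| delta run | 29 | 0.0433 |
| delta run | 41 | 0.0485 |
| delta run | 55 | 0.0502 |
| epsilon run | 3.1 | 0.0100 |
| epsilon run | 9.5 | 0.0234 |
| epsilon run | 18 | 0.0342 |
| epsilon run | 29 | 0.0406 |
| epsilon run | 41 | 0.0444 |
| epsilon run | 55 | 0.0463 |

(standard deviation of a reading: 4 × 10⁻⁴ M)

- Overall: Sub + Rgt -> Prd, with Cat as catalyst.
- Constant volume, constant temperature.
- Readings of a species count what is bound in complexes too.
- An order is taken over about fifteen percent of the charge, up and down.

- order of the initial rate in [Sub], near the charge of the gamma run, the rate being that where two percent of its Sub are Prd (one fixed amount of Prd, the same in the runs compared)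
- order of the initial rate in [Rgt], near the charge of the gamma run, the rate being that where two percent of its Sub are Prd
- Prd in the alpha run at 220 min, as a share of the Sub charged

Over its first interval the gamma run turns 0.0344 min⁻¹ of its Sub charge into Prd, and over its last interval 0.00124 min⁻¹, a fall by a factor of 27.8. My own reading of the first points gives rough orders of 0.678 in Sub, from gamma against epsilon, and 0.330 in Rgt, from delta against epsilon. Late in the gamma run the readings of Prd stand near 44.4 % of the Sub charge and 37.0 % of the Rgt charge, so on those rough orders the two conversions slow the rate by estimated factors of 1.49 and 1.16, together 1.73. The observed fall is larger than that, and a further factor of 16.0 remains, which the stoichiometry of Prd formation does not supply.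

That late slowing looks pseudo-first-order, so the rate at 55 min, 8.69 × 10⁻⁴ min⁻¹, divided by the fade constant loses its time unit and gives 1.72 % of the charge, the remaining yield still to come. The alpha run has the gamma charge, so my reckoning ends at 47.0 %, and by 220 min hardly any of that tail is still to come.

The forecast puts the orders at 0.7 (0.5 to 0.9) and 0.35 (0.15 to 0.6), and the alpha run at 47.5 % (46.3 % to 50.5 %), a little above my figure; its ground for the fade is that it “points to catalyst death”.

The flask gives orders of 0.70 in Sub and 0.33 in Rgt near the gamma charge, and 46.3 % of the Sub charge as Prd in the alpha run at 220 min.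

    Cat + Sub → Cat.Sub (18.12 M⁻¹ min⁻¹)
    Cat.Sub + Rgt → Prd + Cat (33.66 M⁻¹ min⁻¹)
    Cat + E → Q
    2 Sub → G (0.5028 M⁻¹ min⁻¹)

The conversion of two Sub into G is the main reason why the alpha run falls short of its full Sub charge: the alpha run reaches 46.3 % with that step and >99.9 % without it, so the step accounts for 100 % of what is missing. The alpha run, with the gamma charge, stands 1 percentage point above the gamma reading at 55 min, against the remaining yield of 1.72 %. The same reckoning on the epsilon run, from its own last intervals, reads a fade constant of 0.0652 min⁻¹ and a remaining yield of 1.76 % of its Sub charge.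

The earlier runs and the new flask were computed for substances that don't exist; noise was put on by code.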